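The route rests on cutting ring C of unit 2 at C4–C4a and at the interflavan bond C4 (unit 2)–C8 (unit 3). C4, a methine between ring A of unit 2 and ring A of unit 3, is an aldehyde carbon arylated twice; C2 and C3 are the oxygenated carbons of (R)-glyceraldehyde. One Lewis-acid operation closes ring C (C4a attacks the aldehyde) and exchanges the new C4 hydroxyl for C8 of unit 3, setting C4. The precursor is a 3-aryl-3-aryloxy-2-benzyloxypropanal whose aryl ether is ring A of unit 2 with unit 1 para to O1; a C8 bromine (unit 1) and a C4 arylthio group (unit 3) are spectators.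

Key step: step 18

Remarks on the chemistry

- Labels: units 1–4 from the top; rings A (benzo), B (2-aryl), C (pyran). "4β" means the C4 bond is trans to the C3 oxygen and to the C2 aryl group of a (2R,3R) flavan.
- Abbreviations in names: BrEC = 8-bromo-3,5,7,3′,4′-penta-O-benzylepicatechin-4β-yl, i.e. (2R,3R)-2-[3,4-bis(benzyloxy)phenyl]-3,5,7-tris(benzyloxy)-8-bromochroman-4-yl with the C4 bond trans to the C3 benzyloxy group; ArO = 3,5-bis(benzyloxy)-4-(BrEC)phenoxy.
- Descriptor correction: the key-step aldehyde is (2S,3R) in propanal numbering. It has the spatial arrangement of the (2R,3R) flavan; the benzyloxy carbon becomes S only because CHO outranks the aryl-bearing carbon. A (2R,3R) label would denote the C2 epimer.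
- Design changes around the fixed disconnection:
  - A bromine at C8 of unit 1 blocks the most nucleophilic carbon of that unit, so it cannot compete in any of the three cation-forming steps. It leaves in the final hydrogenolysis.
  - Unit 3 enters with a 4β-(2,6-dimethylphenyl)sulfanyl group. It is inert to a hard Lewis acid and is ionised later by Ag+, so no oxidation of the trimer is needed.
  - Ring A of unit 2 is introduced as symmetric phloroglucinol, so the bond to unit 1 has no regiochemical ambiguity; the para oxygen is then freed selectively.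
- Assumption: 1-(benzyloxy)-4-bromobenzene and (R)-2,3-O-isopropylideneglyceraldehyde are purchased, the latter distilled before use.

Step 1
Reactants: 1 (−)-epicatechin
Product: 2 5,7,3′,4′-tetra-O-benzyl-(−)-epicatechin
Conditions: BnBr (4.4 equiv), K2CO3, DMF, 0 °C → rt
Reagents that add atoms: benzyl bromide, BrCc1ccccc1
Why: Williamson ether synthesis in which K2CO3 deprotonates only the four phenols, so the C3 alcohol stays free and the C2 and C3 stereocentres are carried on unchanged.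

Step 2
Reactants: 2 5,7,3′,4′-tetra-O-benzyl-(−)-epicatechin
Product: 3 8-bromo-5,7,3′,4′-tetra-O-benzyl-(−)-epicatechin
Conditions: NBS (1.0 equiv), CH2Cl2, −78 °C → rt
Reagents that add atoms: N-bromosuccinimide, O=C1CCC(=O)N1Br
Why: Electrophilic aromatic bromination should go to C8, which is flanked by the tied-back ring oxygen O1 and is more accessible than C6 between two benzyloxy groups.

Step 3
Reactants: 3 8-bromo-5,7,3′,4′-tetra-O-benzyl-(−)-epicatechin
Product: 4 8-bromo-4β-(2-ethoxyethoxy)-5,7,3′,4′-tetra-O-benzylepicatechin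
Conditions: DDQ (2 equiv), 2-ethoxyethanol (5 equiv), CH2Cl2, rt
Reagents that add atoms: 2-ethoxyethanol, CCOCCO
Why: Oxidative benzylic C–H functionalisation in which DDQ abstracts hydride from C4 and the cation, stabilised by O1 and the C5 and C7 ethers, is trapped by the alcohol anti to the C3 hydroxyl (this centre is ionised again later).

Step 4
Reactants: 4 8-bromo-4β-(2-ethoxyethoxy)-5,7,3′,4′-tetra-O-benzylepicatechin
Product: 5 8-bromo-3,5,7,3′,4′-penta-O-benzyl-4β-(2-ethoxyethoxy)epicatechin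
Conditions: NaH, BnBr, Bu4NI (cat.), DMF, 0 °C → rt
Reagents that add atoms: benzyl bromide, BrCc1ccccc1
Why: Williamson benzylation of the C3 alkoxide, to which the C4 ether, the aryl bromide and the stereocentres are inert.

Step 5
Reactants: 5 8-bromo-3,5,7,3′,4′-penta-O-benzyl-4β-(2-ethoxyethoxy)epicatechin; 6 phloroglucinol
Product: 7 2-(BrEC)benzene-1,3,5-triol
Conditions: BF3·OEt2, 6 (5 equiv), THF–CH2Cl2 (1:3), −40 → 0 °C
Reagents that add atoms: none
Why: Friedel–Crafts alkylation of threefold-symmetric phloroglucinol by the C4 cation gives a single C-adduct, attack anti to the pseudoaxial C3 benzyloxy group sets C4 of unit 1 as 4β, and the C8 bromine together with excess nucleophile suppresses self-condensation and double alkylation.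

Step 6
Reactants: 7 2-(BrEC)benzene-1,3,5-triol
Product: 8 2-(BrEC)-5-(triisopropylsilyloxy)benzene-1,3-diol
Conditions: iPr3SiCl (1.05 equiv), imidazole, DMF, −20 → 0 °C
Reagents that add atoms: chlorotriisopropylsilane, CC(C)[Si](Cl)(C(C)C)C(C)C
Why: Sterically controlled O-silylation should take the hydroxyl para to the flavanyl group, whose neighbours are two hydrogens, while the two ortho hydroxyls are screened by the bulky C4 substituent.

Step 7
Reactants: 8 2-(BrEC)-5-(triisopropylsilyloxy)benzene-1,3-diol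
Product: 9 [3,5-bis(benzyloxy)-4-(BrEC)phenoxy]triisopropylsilane
Conditions: BnBr (2.5 equiv), K2CO3, DMF, rt
Reagents that add atoms: benzyl bromide, BrCc1ccccc1
Why: Williamson etherification of the two remaining phenols, with the hindered triisopropylsilyl aryl ether expected to tolerate carbonate at room temperature.

Step 8
Reactants: 9 [3,5-bis(benzyloxy)-4-(BrEC)phenoxy]triisopropylsilane
Product: 10 3,5-bis(benzyloxy)-4-(BrEC)phenol
Conditions: Bu4NF, AcOH, THF, 0 °C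
Reagents that add atoms: none
Why: Fluoride-induced desilylation frees only the para phenol, the future O1 of unit 2, and acetic acid buffers the phenoxide.

Step 9
Reactants: 11 1-(benzyloxy)-4-bromobenzene; 12 (R)-2,3-O-isopropylideneglyceraldehyde
Product: 14 (S)-[4-(benzyloxy)phenyl][(4R)-2,2-dimethyl-1,3-dioxolan-4-yl]methanol, via 4-(benzyloxy)phenylmagnesium bromide 13 (not isolated)
Conditions: Mg, I2 (cat.), THF, 45 °C; then 12, THF, −78 → −20 °C; H2O
Reagents that add atoms: none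
Why: Grignard addition to the α-alkoxy aldehyde under Felkin–Anh (non-chelation) control in THF should favour the anti adduct with an S carbinol carbon, the minor syn isomer being removed by chromatography.

Step 10
Reactants: 14 (S)-[4-(benzyloxy)phenyl][(4R)-2,2-dimethyl-1,3-dioxolan-4-yl]methanol; 10 3,5-bis(benzyloxy)-4-(BrEC)phenol
Product: 15 (4R)-4-{(R)-[4-(benzyloxy)phenyl](ArO)methyl}-2,2-dimethyl-1,3-dioxolane
Conditions: n-Bu3P, Me2NC(O)N=NC(O)NMe2 (TMAD), 14 (1.5 equiv), toluene, 0 °C → rt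
Reagents that add atoms: none
Why: Mitsunobu etherification in which the phenoxide displaces the alkoxyphosphonium group by SN2 with inversion, turning the S carbinol into the R aryl ether (C2 of unit 2, syn to the C3 oxygen), while toluene, low temperature and the adjacent dioxolane oxygen disfavour ionisation.

Step 11
Reactants: 15 (4R)-4-{(R)-[4-(benzyloxy)phenyl](ArO)methyl}-2,2-dimethyl-1,3-dioxolane
Product: 16 (2R,3R)-3-[4-(benzyloxy)phenyl]-3-(ArO)propane-1,2-diol
Conditions: AcOH–THF–H2O (3:1:1), 45 °C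
Reagents that add atoms: none
Why: Acetal hydrolysis under weak acid should spare the benzylic aryl ether, the benzyl ethers and the C4–aryl bond of unit 1.

Step 12
Reactants: 16 (2R,3R)-3-[4-(benzyloxy)phenyl]-3-(ArO)propane-1,2-diol
Product: 17 (2R,3R)-3-[4-(benzyloxy)phenyl]-3-(ArO)-1-[(tert-butyldiphenylsilyl)oxy]propan-2-ol
Conditions: t-BuPh2SiCl (1.1 equiv), imidazole, CH2Cl2, 0 °C
Reagents that add atoms: tert-butylchlorodiphenylsilane, CC(C)(C)[Si](Cl)(c1ccccc1)c1ccccc1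
Why: Selective O-silylation of the primary hydroxyl by a bulky silyl chloride.

Step 13
Reactants: 17 (2R,3R)-3-[4-(benzyloxy)phenyl]-3-(ArO)-1-[(tert-butyldiphenylsilyl)oxy]propan-2-ol
Product: 18 tert-butyl{[(2R,3R)-2-(benzyloxy)-3-[4-(benzyloxy)phenyl]-3-(ArO)propyl]oxy}diphenylsilane
Conditions: NaH, BnBr, Bu4NI (cat.), THF–DMF (4:1), 0 °C
Reagents that add atoms: benzyl bromide, BrCc1ccccc1
Why: Williamson benzylation of the secondary alkoxide (the C3 oxygen of unit 2), with low temperature and the bulky tert-butyldiphenylsilyl group expected to suppress silyl migration.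

Step 14
Reactants: 18 tert-butyl{[(2R,3R)-2-(benzyloxy)-3-[4-(benzyloxy)phenyl]-3-(ArO)propyl]oxy}diphenylsilane
Product: 19 (2R,3R)-2-(benzyloxy)-3-[4-(benzyloxy)phenyl]-3-(ArO)propan-1-ol
Conditions: Bu4NF, AcOH, THF, 0 °C → rt
Reagents that add atoms: none
Why: Fluoride-mediated desilylation of the primary silyl ether, which touches no other group.

Step 15
Reactants: 19 (2R,3R)-2-(benzyloxy)-3-[4-(benzyloxy)phenyl]-3-(ArO)propan-1-ol
Product: 20 (2S,3R)-2-(benzyloxy)-3-[4-(benzyloxy)phenyl]-3-(ArO)propanal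
Conditions: Dess–Martin periodinane, NaHCO3, CH2Cl2, 0 °C; used at once without chromatography
Reagents that add atoms: none
Why: Dess–Martin oxidation under buffered, non-basic conditions stops at the aldehyde and should avoid α-epimerisation and β-elimination of the aryloxy group if the product is used directly.

Step 16
Reactants: 2 5,7,3′,4′-tetra-O-benzyl-(−)-epicatechin
Product: 21 4β-(2-ethoxyethoxy)-5,7,3′,4′-tetra-O-benzylepicatechin
Conditions: DDQ (2 equiv), 2-ethoxyethanol (5 equiv), CH2Cl2, rt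
Reagents that add atoms: 2-ethoxyethanol, CCOCCO
Why: DDQ-mediated benzylic oxidation at C4 with capture of the cation by the alcohol anti to the C3 hydroxyl.

Step 17
Reactants: 21 4β-(2-ethoxyethoxy)-5,7,3′,4′-tetra-O-benzylepicatechin
Product: 22 4β-[(2,6-dimethylphenyl)sulfanyl]-5,7,3′,4′-tetra-O-benzylepicatechin
Conditions: 2,6-dimethylbenzenethiol (3 equiv), BF3·OEt2, CH2Cl2, −78 → −40 °C
Reagents that add atoms: 2,6-dimethylbenzenethiol, Cc1cccc(C)c1S
Why: Lewis-acid ionisation of the C4 ether followed by capture of the cation by the thiol, a far better nucleophile than C8 of a second molecule, anti to the C3 hydroxyl gives the 4β thioether.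

Step 18
Reactants: 20 (2S,3R)-2-(benzyloxy)-3-[4-(benzyloxy)phenyl]-3-(ArO)propanal; 22 4β-[(2,6-dimethylphenyl)sulfanyl]-5,7,3′,4′-tetra-O-benzylepicatechin
Product: 24 protected trimer [8-bromo-penta-O-benzylepicatechin]-(4β→6)-[3,5,7,4′-tetra-O-benzylepiafzelechin]-(4β→8)-[4β-(2,6-dimethylphenyl)sulfanyl-5,7,3′,4′-tetra-O-benzylepicatechin] (free 3-OH on unit 3), via ring-closed unit 1–unit 2 flavan-4-ol 23 (not isolated)
Conditions: 20 added slowly to 22 (2.5 equiv) and BF3·OEt2 (3 equiv), CH2Cl2 (high dilution), −78 → −30 °C; aq. NaHCO3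
Reagents that add atoms: none
Why: Proposed new method: BF3 activates the aldehyde, an ortho carbon of the ring A ether (the future C4a) attacks it in a Friedel–Crafts hydroxyalkylation, the boron-bound C4 carbinol ionises to a cation stabilised by O1 and the C5 and C7 benzyloxy groups, and C8 of 22 captures it; the closest known reaction types are the acid-promoted cyclisation of 3-aryloxypropanals to chroman-4-ols, the Lewis-acid C4 arylation of flavan-3,4-diol derivatives and the one-pot double arylation of aldehydes to diarylmethines. Ring C closes by a 6-exo-trig electrophilic aromatic substitution (C4–C4a); both ortho carbons of the ether ring are equivalent and unit 1 sits para to O1, so the 4→6 link to unit 1 needs no selection. C4 is the only new stereocentre: in the half-chair cation the C2 aryl group is pseudoequatorial and the C3 benzyloxy group pseudoaxial, so the nucleophile should add anti to the C3 oxygen and give the 3,4-trans (4β) product, as in known C4 arylations of 2,3-cis flavans. The step needs C8 and not C6 of 22, which the smaller hindrance at C8 (ring oxygen on one side) and the extra crowding of C6 by the C4 arylthio group should secure. It also needs ring closure to outrun intermolecular attack on the aldehyde, which the six-membered intramolecular pathway under dilution should secure. The C8 bromine removes the best nucleophilic carbon of unit 1 and the hindered arylthio group is inert to the hard Lewis acid, so neither spectator competes.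

Step 19
Reactants: 24 protected trimer; 3 8-bromo-5,7,3′,4′-tetra-O-benzyl-(−)-epicatechin
Product: 25 protected tetramer [8-bromo-penta-O-benzylepicatechin]-(4β→6)-[3,5,7,4′-tetra-O-benzylepiafzelechin]-(4β→8)-[5,7,3′,4′-tetra-O-benzylepicatechin]-(4β→6)-[8-bromo-5,7,3′,4′-tetra-O-benzylepicatechin]
Conditions: AgBF4 (1.5 equiv), 3 (5 equiv), 4 Å sieves, THF–CH2Cl2, −40 → 0 °C, slow addition of 24; Et3N quench
Reagents that add atoms: none
Why: Thiophilic Ag+ ionises the C4–S bond of unit 3 and the cation undergoes Friedel–Crafts alkylation at C6 of 3, the only free ring A carbon once C8 is blocked by bromine, anti to the C3 hydroxyl to give the 3,4-trans (4β→6) bond.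

Step 20
Reactants: 25 protected tetramer
Product: 26 epicatechin-(4β→6)-epiafzelechin-(4β→8)-epicatechin-(4β→6)-epicatechin (CNP0103636.1)
Conditions: H2 (1 atm), Pd(OH)2/C, Et3N (2.5 equiv), THF–MeOH–H2O, rt
Reagents that add atoms: none
Why: Catalytic hydrogenolysis should cleave all seventeen benzyl ethers and both aryl C–Br bonds, with Et3N taking up HBr so that the acid-labile interflavan bonds, the C2–O1 bonds and all stereocentres remain untouched.

Compound list

1 | (−)-epicatechin, (2R,3R)-2-(3,4-dihydroxyphenyl)chromane-3,5,7-triol | O[C@@H]1Cc2c(O)cc(O)cc2O[C@@H]1c1ccc(O)c(O)c1 | starting material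
2 | 5,7,3′,4′-tetra-O-benzyl-(−)-epicatechin (2R,3R; free 3-OH) | O[C@@H]1Cc2c(OCc9ccccc9)cc(OCc9ccccc9)cc2O[C@@H]1c1ccc(OCc9ccccc9)c(OCc9ccccc9)c1 | intermediate
3 | 8-bromo-5,7,3′,4′-tetra-O-benzyl-(−)-epicatechin | O[C@@H]1Cc2c(OCc9ccccc9)cc(OCc9ccccc9)c(Br)c2O[C@@H]1c1ccc(OCc9ccccc9)c(OCc9ccccc9)c1 | intermediate
4 | 8-bromo-4β-(2-ethoxyethoxy)-5,7,3′,4′-tetra-O-benzylepicatechin (2,3-cis-3,4-trans; free 3-OH) | CCOCCO[C@H]1c2c(OCc9ccccc9)cc(OCc9ccccc9)c(Br)c2O[C@H](c2ccc(OCc9ccccc9)c(OCc9ccccc9)c2)[C@@H]1O | intermediate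
5 | 8-bromo-3,5,7,3′,4′-penta-O-benzyl-4β-(2-ethoxyethoxy)epicatechin | CCOCCO[C@H]1c2c(OCc9ccccc9)cc(OCc9ccccc9)c(Br)c2O[C@H](c2ccc(OCc9ccccc9)c(OCc9ccccc9)c2)[C@@H]1OCc9ccccc9 | intermediate
6 | phloroglucinol (benzene-1,3,5-triol) | Oc1cc(O)cc(O)c1 | starting material
7 | 2-(BrEC)benzene-1,3,5-triol | Oc1cc(O)c([C@H]4c5c(OCc9ccccc9)cc(OCc9ccccc9)c(Br)c5O[C@H](c5ccc(OCc9ccccc9)c(OCc9ccccc9)c5)[C@@H]4OCc9ccccc9)c(O)c1 | intermediate
8 | 2-(BrEC)-5-(triisopropylsilyloxy)benzene-1,3-diol | CC(C)[Si](C(C)C)(C(C)C)Oc1cc(O)c([C@H]4c5c(OCc9ccccc9)cc(OCc9ccccc9)c(Br)c5O[C@H](c5ccc(OCc9ccccc9)c(OCc9ccccc9)c5)[C@@H]4OCc9ccccc9)c(O)c1 | intermediate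
9 | [3,5-bis(benzyloxy)-4-(BrEC)phenoxy]triisopropylsilane | CC(C)[Si](C(C)C)(C(C)C)Oc1cc(OCc9ccccc9)c([C@H]4c5c(OCc9ccccc9)cc(OCc9ccccc9)c(Br)c5O[C@H](c5ccc(OCc9ccccc9)c(OCc9ccccc9)c5)[C@@H]4OCc9ccccc9)c(OCc9ccccc9)c1 | intermediate
10 | 3,5-bis(benzyloxy)-4-(BrEC)phenol | Oc1cc(OCc9ccccc9)c([C@H]4c5c(OCc9ccccc9)cc(OCc9ccccc9)c(Br)c5O[C@H](c5ccc(OCc9ccccc9)c(OCc9ccccc9)c5)[C@@H]4OCc9ccccc9)c(OCc9ccccc9)c1 | intermediate
11 | 1-(benzyloxy)-4-bromobenzene | Brc1ccc(OCc2ccccc2)cc1 | starting material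
12 | (R)-2,3-O-isopropylideneglyceraldehyde, (4R)-2,2-dimethyl-1,3-dioxolane-4-carbaldehyde | CC1(C)OC[C@H](C=O)O1 | starting material
13 | 4-(benzyloxy)phenylmagnesium bromide | Br[Mg]c1ccc(OCc2ccccc2)cc1 | intermediate (not isolated)
14 | (S)-[4-(benzyloxy)phenyl][(4R)-2,2-dimethyl-1,3-dioxolan-4-yl]methanol (anti adduct) | c9ccccc9COc1ccc([C@H](O)[C@H]2COC(C)(C)O2)cc1 | intermediate
15 | (4R)-4-{(R)-[4-(benzyloxy)phenyl](ArO)methyl}-2,2-dimethyl-1,3-dioxolane | c9ccccc9COc1ccc([C@@H](Oc3cc(OCc9ccccc9)c([C@H]4c5c(OCc9ccccc9)cc(OCc9ccccc9)c(Br)c5O[C@H](c5ccc(OCc9ccccc9)c(OCc9ccccc9)c5)[C@@H]4OCc9ccccc9)c(OCc9ccccc9)c3)[C@H]2COC(C)(C)O2)cc1 | intermediate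
16 | (2R,3R)-3-[4-(benzyloxy)phenyl]-3-(ArO)propane-1,2-diol | c9ccccc9COc1ccc([C@@H](Oc3cc(OCc9ccccc9)c([C@H]4c5c(OCc9ccccc9)cc(OCc9ccccc9)c(Br)c5O[C@H](c5ccc(OCc9ccccc9)c(OCc9ccccc9)c5)[C@@H]4OCc9ccccc9)c(OCc9ccccc9)c3)[C@H](O)CO)cc1 | intermediate
17 | (2R,3R)-3-[4-(benzyloxy)phenyl]-3-(ArO)-1-[(tert-butyldiphenylsilyl)oxy]propan-2-ol | c9ccccc9COc1ccc([C@@H](Oc3cc(OCc9ccccc9)c([C@H]4c5c(OCc9ccccc9)cc(OCc9ccccc9)c(Br)c5O[C@H](c5ccc(OCc9ccccc9)c(OCc9ccccc9)c5)[C@@H]4OCc9ccccc9)c(OCc9ccccc9)c3)[C@H](O)CO[Si](c2ccccc2)(c2ccccc2)C(C)(C)C)cc1 | intermediate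
18 | tert-butyl{[(2R,3R)-2-(benzyloxy)-3-[4-(benzyloxy)phenyl]-3-(ArO)propyl]oxy}diphenylsilane | c9ccccc9COc1ccc([C@@H](Oc3cc(OCc9ccccc9)c([C@H]4c5c(OCc9ccccc9)cc(OCc9ccccc9)c(Br)c5O[C@H](c5ccc(OCc9ccccc9)c(OCc9ccccc9)c5)[C@@H]4OCc9ccccc9)c(OCc9ccccc9)c3)[C@H](OCc9ccccc9)CO[Si](c2ccccc2)(c2ccccc2)C(C)(C)C)cc1 | intermediate
19 | (2R,3R)-2-(benzyloxy)-3-[4-(benzyloxy)phenyl]-3-(ArO)propan-1-ol | c9ccccc9COc1ccc([C@@H](Oc3cc(OCc9ccccc9)c([C@H]4c5c(OCc9ccccc9)cc(OCc9ccccc9)c(Br)c5O[C@H](c5ccc(OCc9ccccc9)c(OCc9ccccc9)c5)[C@@H]4OCc9ccccc9)c(OCc9ccccc9)c3)[C@H](OCc9ccccc9)CO)cc1 | intermediate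
20 | (2S,3R)-2-(benzyloxy)-3-[4-(benzyloxy)phenyl]-3-(ArO)propanal (key-step precursor) | c9ccccc9COc1ccc([C@@H](Oc3cc(OCc9ccccc9)c([C@H]4c5c(OCc9ccccc9)cc(OCc9ccccc9)c(Br)c5O[C@H](c5ccc(OCc9ccccc9)c(OCc9ccccc9)c5)[C@@H]4OCc9ccccc9)c(OCc9ccccc9)c3)[C@H](OCc9ccccc9)C=O)cc1 | intermediate
21 | 4β-(2-ethoxyethoxy)-5,7,3′,4′-tetra-O-benzylepicatechin (free 3-OH) | CCOCCO[C@H]1c2c(OCc9ccccc9)cc(OCc9ccccc9)cc2O[C@H](c2ccc(OCc9ccccc9)c(OCc9ccccc9)c2)[C@@H]1O | intermediate
22 | 4β-[(2,6-dimethylphenyl)sulfanyl]-5,7,3′,4′-tetra-O-benzylepicatechin (free 3-OH; key-step partner) | Cc1cccc(C)c1S[C@H]1c2c(OCc9ccccc9)cc(OCc9ccccc9)cc2O[C@H](c2ccc(OCc9ccccc9)c(OCc9ccccc9)c2)[C@@H]1O | intermediate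
23 | ring-closed unit 1–unit 2 flavan-4-ol: (2R,3R)-3,5,7-tris(benzyloxy)-2-[4-(benzyloxy)phenyl]-6-(BrEC)chroman-4-ol, both C4 epimers | c9ccccc9COc1ccc([C@H]2Oc3cc(OCc9ccccc9)c([C@H]4c5c(OCc9ccccc9)cc(OCc9ccccc9)c(Br)c5O[C@H](c5ccc(OCc9ccccc9)c(OCc9ccccc9)c5)[C@@H]4OCc9ccccc9)c(OCc9ccccc9)c3C(O)[C@H]2OCc9ccccc9)cc1 | intermediate (not isolated)
24 | protected trimer: [8-bromo-penta-O-benzylepicatechin]-(4β→6)-[3,5,7,4′-tetra-O-benzylepiafzelechin]-(4β→8)-[4β-(2,6-dimethylphenyl)sulfanyl-5,7,3′,4′-tetra-O-benzylepicatechin], free 3-OH on unit 3 | c9ccccc9COc1ccc([C@H]2Oc3cc(OCc9ccccc9)c([C@H]4c5c(OCc9ccccc9)cc(OCc9ccccc9)c(Br)c5O[C@H](c5ccc(OCc9ccccc9)c(OCc9ccccc9)c5)[C@@H]4OCc9ccccc9)c(OCc9ccccc9)c3[C@H](c3c(OCc9ccccc9)cc(OCc9ccccc9)c4c3O[C@H](c3ccc(OCc9ccccc9)c(OCc9ccccc9)c3)[C@H](O)[C@H]4Sc3c(C)cccc3C)[C@H]2OCc9ccccc9)cc1 | intermediate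
25 | protected tetramer: [8-bromo-penta-O-benzylepicatechin]-(4β→6)-[3,5,7,4′-tetra-O-benzylepiafzelechin]-(4β→8)-[5,7,3′,4′-tetra-O-benzylepicatechin]-(4β→6)-[8-bromo-5,7,3′,4′-tetra-O-benzylepicatechin], free 3-OH on units 3 and 4 | c9ccccc9COc1ccc([C@H]2Oc3cc(OCc9ccccc9)c([C@H]4c5c(OCc9ccccc9)cc(OCc9ccccc9)c(Br)c5O[C@H](c5ccc(OCc9ccccc9)c(OCc9ccccc9)c5)[C@@H]4OCc9ccccc9)c(OCc9ccccc9)c3[C@H](c3c(OCc9ccccc9)cc(OCc9ccccc9)c4c3O[C@H](c3ccc(OCc9ccccc9)c(OCc9ccccc9)c3)[C@H](O)[C@H]4c3c(OCc9ccccc9)c(Br)c4c(c3OCc9ccccc9)C[C@@H](O)[C@@H](c3ccc(OCc9ccccc9)c(OCc9ccccc9)c3)O4)[C@H]2OCc9ccccc9)cc1 | intermediate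
26 | epicatechin-(4β→6)-epiafzelechin-(4β→8)-epicatechin-(4β→6)-epicatechin (CNP0103636.1) | Oc1ccc([C@H]2Oc3cc(O)c([C@H]4c5c(O)cc(O)cc5O[C@H](c5ccc(O)c(O)c5)[C@@H]4O)c(O)c3[C@H](c3c(O)cc(O)c4c3O[C@H](c3ccc(O)c(O)c3)[C@H](O)[C@H]4c3c(O)cc4c(c3O)C[C@@H](O)[C@@H](c3ccc(O)c(O)c3)O4)[C@H]2O)cc1 | target

Total step count: 20 steps.
Longest linear sequence: 17 steps (1 → 2 → 3 → 4 → 5 → 7 → 8 → 9 → 10 → 15 → 16 → 17 → 18 → 19 → 20 → 24 → 25 → 26).

The three steps most likely to fail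

Step 18 (key step, proposed new method). The processes that may go wrong are:
- the C4 cation may lose a proton to a flav-3-ene, or be captured by a free ortho carbon of a second molecule of 20 (oligomerisation), before 22 arrives;
- 22 may attack the activated aldehyde before ring closure;
- the acyclic benzylic aryl ether may ionise, or the α-carbon may enolise, with loss of the C2 or C3 configuration.

The fallback divides the operation into its two known halves and sets out from 20. Ring closure alone with Me2AlCl (CH2Cl2, −78 °C), where the aluminium alkoxide should not ionise, would give the flavan-4-ol 23 as an isolated compound. Acetylation (Ac2O, pyridine, DMAP) would give the C4 acetate of 23 F1. The established hard-acid arylation of a 4-acyloxyflavan (BF3·OEt2, CH2Cl2, −78 °C, excess 22) would then return to the route at 24.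

Step 19. Attack by the hindered, bromine-deactivated C6 of 3 may be slower than self-condensation of 24 through the free C8 of unit 2, or than capture of the cation by traces of water. Silver-bound thiolate may also re-add. The fallback sets out from 24 and separates sulfur removal from C–C bond formation. AgBF4 with excess 2-ethoxyethanol in THF would exchange the thioether for oxygen and give the 4β-(2-ethoxyethoxy) trimer F2. Coupling of F2 with excess 3 under catalytic Me3SiOTf (CH2Cl2, −78 → −20 °C) is a reversible hard-acid activation, in which the cation is regenerated until C6 captures it. It would return to the route at 25.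

Step 10. The alkoxyphosphonium salt may ionise at the electron-rich 4-benzyloxybenzylic carbon (loss of configuration at the future C2 of unit 2) or eliminate, and the two bulky partners may react slowly. The fallback sets out from 12 and makes ring B electron-poor during the substitution.
- 4-Iodophenol would be acylated (pivaloyl chloride, pyridine) to 4-iodophenyl pivalate F3.
- Iodine–magnesium exchange (iPrMgCl·LiCl, THF, −20 °C) would give 4-(pivaloyloxy)phenylmagnesium chloride F4.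
- Addition of F4 to 12 at −40 °C would give the anti carbinol 4-{(S)-hydroxy[(4R)-2,2-dimethyl-1,3-dioxolan-4-yl]methyl}phenyl pivalate F5.
- Mitsunobu reaction of F5 with 10 (n-Bu3P, TMAD, toluene) would give the inverted aryl ether 4-{(R)-(ArO)[(4R)-2,2-dimethyl-1,3-dioxolan-4-yl]methyl}phenyl pivalate F6.
- NaOMe in MeOH would free the phenol 4-{(R)-(ArO)[(4R)-2,2-dimethyl-1,3-dioxolan-4-yl]methyl}phenol F7.
- BnBr with K2CO3 in DMF would return to the route at 15.

Further compounds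

F1 | step 18 | C4 acetate of 23, (2R,3S)-3,5,7-tris(benzyloxy)-2-[4-(benzyloxy)phenyl]-6-(BrEC)chroman-4-yl acetate, both C4 epimers | c9ccccc9COc1ccc([C@H]2Oc3cc(OCc9ccccc9)c([C@H]4c5c(OCc9ccccc9)cc(OCc9ccccc9)c(Br)c5O[C@H](c5ccc(OCc9ccccc9)c(OCc9ccccc9)c5)[C@@H]4OCc9ccccc9)c(OCc9ccccc9)c3C(OC(C)=O)[C@H]2OCc9ccccc9)cc1
F2 | step 19 | 4β-(2-ethoxyethoxy) trimer, 24 with the arylsulfanyl group of unit 3 replaced by 2-ethoxyethoxy | c9ccccc9COc1ccc([C@H]2Oc3cc(OCc9ccccc9)c([C@H]4c5c(OCc9ccccc9)cc(OCc9ccccc9)c(Br)c5O[C@H](c5ccc(OCc9ccccc9)c(OCc9ccccc9)c5)[C@@H]4OCc9ccccc9)c(OCc9ccccc9)c3[C@H](c3c(OCc9ccccc9)cc(OCc9ccccc9)c4c3O[C@H](c3ccc(OCc9ccccc9)c(OCc9ccccc9)c3)[C@H](O)[C@H]4OCCOCC)[C@H]2OCc9ccccc9)cc1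
F3 | step 10 | 4-iodophenyl pivalate | CC(C)(C)C(=O)Oc1ccc(I)cc1
F4 | step 10 | 4-(pivaloyloxy)phenylmagnesium chloride | CC(C)(C)C(=O)Oc1ccc([Mg]Cl)cc1
F5 | step 10 | 4-{(S)-hydroxy[(4R)-2,2-dimethyl-1,3-dioxolan-4-yl]methyl}phenyl pivalate | CC(C)(C)C(=O)Oc1ccc([C@H](O)[C@H]2COC(C)(C)O2)cc1
F6 | step 10 | 4-{(R)-(ArO)[(4R)-2,2-dimethyl-1,3-dioxolan-4-yl]methyl}phenyl pivalate | CC(C)(C)C(=O)Oc1ccc([C@@H](Oc3cc(OCc9ccccc9)c([C@H]4c5c(OCc9ccccc9)cc(OCc9ccccc9)c(Br)c5O[C@H](c5ccc(OCc9ccccc9)c(OCc9ccccc9)c5)[C@@H]4OCc9ccccc9)c(OCc9ccccc9)c3)[C@H]2COC(C)(C)O2)cc1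
F7 | step 10 | 4-{(R)-(ArO)[(4R)-2,2-dimethyl-1,3-dioxolan-4-yl]methyl}phenol | Oc1ccc([C@@H](Oc3cc(OCc9ccccc9)c([C@H]4c5c(OCc9ccccc9)cc(OCc9ccccc9)c(Br)c5O[C@H](c5ccc(OCc9ccccc9)c(OCc9ccccc9)c5)[C@@H]4OCc9ccccc9)c(OCc9ccccc9)c3)[C@H]2COC(C)(C)O2)cc1
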